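| flask | substrate | gas phase | remark | time |
|---|---|---|---|---|
| red | 1.1 M | 29 mM (held) | run made earlier |  |
| violet | 1.8 M | 29 mM (held) | run made earlier |  |
| flask | 0.80 M | 29 mM (held) |  | 25 h |

| run | time / h | target / % |
|---|---|---|
| red | 2.00 | 2.2 |
| red | 3.00 | 2.7 |
| red | 5.00 | 4.4 |
| red | 8.00 | 6.1 |
| red | 10.0 | 7.5 |
| red | 15.0 | 8.7 |
| red | 25.0 | 10.3 |
| violet | 2.00 | 2.0 |
| violet | 3.00 | 2.6 |
| violet | 5.00 | 3.7 |
| violet | 8.00 | 4.8 |
| violet | 10.0 | 4.8 |
| violet | 15.0 | 5.4 |
| violet | 25.0 | 6.7 |

(scatter of a reading: 0.3 percentage points)

- in percentages every species weighs as the substrate in it: one side product counts as two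
- at the start none of the gas is dissolved
- steps thought possible: gas phase <-> dissolved gas; substrate + dissolved gas -> target; substrate + target -> side product

- target at 25 h, in percent of the substrate charged
- concentration of dissolved gas in solution at 25 h, in percent of saturation

At the last reading of the red run, 89.7% of the charge was still something other than target, yet the target had gained just 1.6 percentage points in the last 10.0 h. Making and losing target each take one substrate, so with the dissolved gas steady, substrate cancels from their ratio: making over loss equals ceiling over target. The ceiling is the target concentration at which the two balance, a steady state.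

I read the ceiling from each run apart, by the same reckoning. In the red run the target rose at 0.00968 M h⁻¹ over the first 5.00 h and at 0.00176 M h⁻¹ over the last stretch. Drawing the rate straight against mean target down to zero gave 0.122 M. The violet run, with its different charge, gave 0.125 M. But both share one weakness, which I left uncorrected: the late slope stands on less substrate than the early one. I carried their mean, 0.124 M, as the ceiling.

For the flask I took making at 0.0110 h⁻¹ per unit of substrate, from the first red reading, and loss at 0.5 of making on average. That gave a mean substrate of 0.665 M. Target climbing exponentially towards the ceiling then gave 11.9%. The forecast said 12.7% and 93% of saturation, on the ground that “Both rates scale with substrate”, with a plateau of about 0.135 M. My target is lower than its figure, and I made no saturation figure of my own.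

The flask gave 12.9% of target, with dissolved gas at 93.4% of saturation.

    gas phase ⇌ dissolved gas, rate k1*(csat - [dissolved gas]) (kL = 3.50 h⁻¹)
    substrate + dissolved gas → target (k = 0.520 M⁻¹ h⁻¹)
    substrate + target → side product (k = 0.110 M⁻¹ h⁻¹)

The flask's 0.103 M of target puts the ceiling I read at 1.20 times the target, and in the flask substrate went to target 1.2 times as fast as to side product at 25.0 h. In the neighbour charged with 0.48 M of substrate, the ceiling I carried is 25.8% of the charge, and the same reckoning gave 15.2%. That neighbour held 17.6% of target at 25.0 h.

(The numbers in the tables were computed with constants of no real substance; the scatter is artificial.)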